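The route cuts the pyrrole ring of the indole at C2–C3 and N1–C7a. The benzene ring (C3a, C4, C5, C6, C7, C7a) carries C3 and N1 on neighbouring carbons and bromine at C5 and C6, the substitution pattern of 1,2,4,5-tetrabromobenzene. The precursor is therefore 2,4,5-tribromobenzaldehyde, whose aldehyde carbon becomes C3 and whose single ortho bromine marks C7a. In one operation methyl isocyanoacetate condenses with the aldehyde and copper joins the nitrogen to C7a, closing the pyrrole ring as a 5,6-dibromoindole-2-carboxylate. The C2 carboxyl group is then removed, and the aminomethyl arm, the C2 bromine and the N-oxide follow by ordinary indole chemistry.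

Key step: step 2

Remark: the target has no stereocentre; oxazoline 7 is a racemic, transient species whose two stereocentres disappear in the following elimination.

Step 1
Reactants: 1 1,2,4,5-tetrabromobenzene; 2 N,N-dimethylformamide
Product: 5 2,4,5-tribromobenzaldehyde, via 2,4,5-tribromophenylmagnesium chloride 3 (not isolated), via chloromagnesium (dimethylamino)(2,4,5-tribromophenyl)methanolate 4 (not isolated)
Conditions: iPrMgCl·LiCl (1.05 equiv), THF, −40 °C; then DMF (2), −40 °C → rt; aq. HCl
Reagents that add atoms: none
Why: Bromine–magnesium exchange with the turbo-Grignard reagent acts on one of four equivalent C–Br bonds, so only one monoaldehyde is possible; a second exchange is disfavoured on the electron-rich arylmagnesium, the ortho-bromo Grignard 3 is stable to aryne formation in the cold, and Bouveault formylation with DMF followed by acid hydrolysis of 4 should give 5.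

Step 2
Reactants: 5 2,4,5-tribromobenzaldehyde; 6 methyl isocyanoacetate
Product: 10 methyl 5,6-dibromo-1H-indole-2-carboxylate, via methyl trans-5-(2,4,5-tribromophenyl)-4,5-dihydro-1,3-oxazole-4-carboxylate 7 (not isolated), via methyl (2Z)-2-formamido-3-(2,4,5-tribromophenyl)prop-2-enoate 8 (not isolated), via methyl 5,6-dibromo-1-formyl-1H-indole-2-carboxylate 9 (not isolated)
Conditions: CuI (10 mol %), Cs2CO3 (2 equiv), DMSO, 80 °C, N2
Reagents that add atoms: none
Why: Carbonate deprotonates 6, the α-isocyano ester anion adds to the aldehyde of 5, the alkoxide closes onto the isocyanide carbon to oxazoline 7, and base-induced β-elimination opens 7 to the (Z)-formamidoacrylate 8, so that C2–C3 is made as a C=C bond. The amide nitrogen of 8 binds monovalent copper, which inserts into the neighbouring C–Br bond; C–N reductive elimination from the six-membered cupracycle (trivalent copper) forms N1–C7a, and the labile N-formyl group of 9 is then cleaved by carbonate and the water formed in the flask to leave the NH indole 10. The closest known reaction type is the copper-catalysed condensation, C–N coupling and deformylation cascade of 2-halobenzaldehydes with isocyanoacetates to indole-2-carboxylates. The five-membered pyrrole ring is closed by this intramolecular Goldberg N-arylation, the nitrogen attacking the ipso carbon of the C–Br bond that sits five atoms away. No stereocentre is formed; only the Z geometry of 8 matters, and it is the thermodynamically preferred isomer, which places nitrogen beside the ortho carbon. The selectivity needed is among three C–Br bonds and is secured by the substrate: the aldehyde has one ortho bromine only (the other ortho position is C–H), the tethered amide can reach that bromine alone, and ligand-free CuI at 80 °C should not couple the remote bromines intermolecularly at a competitive rate.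

Step 3
Reactants: 10 methyl 5,6-dibromo-1H-indole-2-carboxylate
Product: 12 5,6-dibromo-1-methyl-1H-indole-2-carboxylic acid, via methyl 5,6-dibromo-1-methyl-1H-indole-2-carboxylate 11 (not isolated)
Conditions: KOH, MeI, DMSO, rt; then H2O, 60 °C; aq. HCl
Reagents that add atoms: iodomethane, CI; potassium hydroxide, [K+].[OH-] (its oxygen becomes the carboxyl OH)
Why: The acidic N–H of the indole-2-carboxylate is deprotonated by KOH in DMSO and the indolide is N-methylated by MeI (SN2 alkylation), after which added water saponifies the methyl ester and destroys excess MeI, with the aryl bromides inert to hydroxide.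

Step 4
Reactants: 12 5,6-dibromo-1-methyl-1H-indole-2-carboxylic acid
Product: 13 5,6-dibromo-1-methyl-1H-indole
Conditions: Ag2CO3 (10 mol %), AcOH (5 mol %), DMSO, 120 °C
Reagents that add atoms: none
Why: Silver-catalysed protodecarboxylation: the silver carboxylate loses CO2 to a 2-indolylsilver species stabilised by the adjacent nitrogen, which is protonated by AcOH, and monovalent silver does not insert into the C5–Br and C6–Br bonds.

Step 5
Reactants: 13 5,6-dibromo-1-methyl-1H-indole
Product: 14 1-(5,6-dibromo-1-methyl-1H-indol-3-yl)-N,N-dimethylmethanamine (5,6-dibromo-1-methylgramine)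
Conditions: CH2=NMe2+ I− (Eschenmoser's salt, 1.2 equiv), MeCN, 60 °C; aq. NaOH
Reagents that add atoms: N,N-dimethylmethyleneiminium iodide (Eschenmoser's salt), C=[N+](C)C.[I-]
Why: Mannich reaction with the preformed iminium ion, in which C3, the most nucleophilic position of the 1-methylindole, attacks CH2=NMe2+ by electrophilic aromatic substitution; the two ring bromines slow the reaction but do not divert it.

Step 6
Reactants: 14 1-(5,6-dibromo-1-methyl-1H-indol-3-yl)-N,N-dimethylmethanamine
Product: 15 1-(2,5,6-tribromo-1-methyl-1H-indol-3-yl)-N,N-dimethylmethanamine (2,5,6-tribromo-1-methylgramine)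
Conditions: NBS (1.05 equiv), CH2Cl2/TFA (10:1), 0 °C, dark; aq. Na2S2O3/NaHCO3
Reagents that add atoms: N-bromosuccinimide, O=C1CCC(=O)N1Br
Why: Electrophilic bromination of a 3-alkylindole at C2, the only free pyrrole position; TFA keeps the amine protonated so that it is neither N-brominated nor able to expel the side chain as an iminium ion after ipso attack at C3, and the N-methyl group prevents formation of a neutral 3-methyleneindolenine.

Step 7
Reactants: 15 1-(2,5,6-tribromo-1-methyl-1H-indol-3-yl)-N,N-dimethylmethanamine
Product: 16 1-(2,5,6-tribromo-1-methyl-1H-indol-3-yl)-N,N-dimethylmethanamine N-oxide (target)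
Conditions: mCPBA (1.05 equiv), CH2Cl2, 0 °C; filtration through basic Al2O3
Reagents that add atoms: 3-chloroperbenzoic acid, OOC(=O)c1cccc(Cl)c1
Why: Peracid N-oxidation of a trialkylamine, whose lone pair is far more nucleophilic than the electron-poor tribromoindole π system, so one equivalent at 0 °C should oxidise nitrogen only; the two N-methyl groups are identical, so no stereocentre arises.

Compound list
1 | 1,2,4,5-tetrabromobenzene | Brc1cc(Br)c(Br)cc1Br | starting material
2 | N,N-dimethylformamide | CN(C)C=O | starting material
3 | 2,4,5-tribromophenylmagnesium chloride | Cl[Mg]c1cc(Br)c(Br)cc1Br | intermediate (not isolated)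
4 | chloromagnesium (dimethylamino)(2,4,5-tribromophenyl)methanolate (racemic) | CN(C)C(O[Mg]Cl)c1cc(Br)c(Br)cc1Br | intermediate (not isolated)
5 | 2,4,5-tribromobenzaldehyde | O=Cc1cc(Br)c(Br)cc1Br | intermediate
6 | methyl isocyanoacetate | [C-]#[N+]CC(=O)OC | starting material
7 | methyl trans-5-(2,4,5-tribromophenyl)-4,5-dihydro-1,3-oxazole-4-carboxylate (racemic, one enantiomer drawn) | COC(=O)[C@@H]1N=CO[C@H]1c1cc(Br)c(Br)cc1Br | intermediate (not isolated)
8 | methyl (2Z)-2-formamido-3-(2,4,5-tribromophenyl)prop-2-enoate | COC(=O)/C(NC=O)=C/c1cc(Br)c(Br)cc1Br | intermediate (not isolated)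
9 | methyl 5,6-dibromo-1-formyl-1H-indole-2-carboxylate | COC(=O)c1cc2cc(Br)c(Br)cc2n1C=O | intermediate (not isolated)
10 | methyl 5,6-dibromo-1H-indole-2-carboxylate | COC(=O)c1cc2cc(Br)c(Br)cc2[nH]1 | intermediate
11 | methyl 5,6-dibromo-1-methyl-1H-indole-2-carboxylate | COC(=O)c1cc2cc(Br)c(Br)cc2n1C | intermediate (not isolated)
12 | 5,6-dibromo-1-methyl-1H-indole-2-carboxylic acid | OC(=O)c1cc2cc(Br)c(Br)cc2n1C | intermediate
13 | 5,6-dibromo-1-methyl-1H-indole | Cn1ccc2cc(Br)c(Br)cc21 | intermediate
14 | 1-(5,6-dibromo-1-methyl-1H-indol-3-yl)-N,N-dimethylmethanamine | CN(C)Cc1cn(C)c2cc(Br)c(Br)cc12 | intermediate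
15 | 1-(2,5,6-tribromo-1-methyl-1H-indol-3-yl)-N,N-dimethylmethanamine | CN(C)Cc1c(Br)n(C)c2cc(Br)c(Br)cc12 | intermediate
16 | 1-(2,5,6-tribromo-1-methyl-1H-indol-3-yl)-N,N-dimethylmethanamine N-oxide | Cn1c(Br)c(C[N+](C)(C)[O-])c2cc(Br)c(Br)cc21 | target

Total step count: 7
Longest linear sequence: 7 steps (1 → 5 → 10 → 12 → 13 → 14 → 15 → 16)

Steps most likely to fail

Step 2. Ring closure may be outrun by intermolecular C–N coupling through the remote bromines, or the cascade may stall after the condensation while the isocyanoacetate is consumed by base. The fallback separates the two bond formations and sets out from 5. Horner–Wadsworth–Emmons olefination of 5 with methyl 2-[(tert-butoxycarbonyl)amino]-2-(dimethoxyphosphoryl)acetate and DBU in CH2Cl2 should give methyl (2Z)-2-[(tert-butoxycarbonyl)amino]-3-(2,4,5-tribromophenyl)prop-2-enoate F1. Intramolecular Goldberg amidation of F1 (CuI, N,N'-dimethylethane-1,2-diamine, K2CO3, toluene, 100 °C) should then close the ring to 1-tert-butyl 2-methyl 5,6-dibromo-1H-indole-1,2-dicarboxylate F2. Removal of the carbamate with TFA in CH2Cl2 comes back to the route at 10.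

Step 6. Ipso attack of the brominating agent at C3 with loss of the aminomethyl arm, or oxidation at the amine, may compete with substitution at C2. The fallback sets out from 13, places the C2 bromine without any amine present and brings in the nitrogen last. Pyridinium tribromide in tert-butanol should oxidise 13 to 3,3,5,6-tetrabromo-1-methyl-1,3-dihydro-2H-indol-2-one F3. Zn dust in AcOH should remove the two C3 bromines to give 5,6-dibromo-1-methyl-1,3-dihydro-2H-indol-2-one F4. Vilsmeier–Haack haloformylation with POBr3/DMF should give 2,5,6-tribromo-1-methyl-1H-indole-3-carbaldehyde F5. Reductive amination of F5 with dimethylamine and NaBH(OAc)3 in 1,2-dichloroethane comes back to the route at 15.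

Step 4. Decarboxylation may stall on the electron-poor acid, or forcing it may cause reductive loss of ring bromine. The fallback leaves this step out and uses the carboxyl group itself as the leaving group for bromine; it sets out from 11, isolated by working up step 3 before water is added. A Mannich reaction of 11 with Eschenmoser's salt in refluxing MeCN should give methyl 5,6-dibromo-3-[(dimethylamino)methyl]-1-methyl-1H-indole-2-carboxylate F6. Saponification with LiOH in THF/H2O should give 5,6-dibromo-3-[(dimethylamino)methyl]-1-methyl-1H-indole-2-carboxylic acid F7, a zwitterion whose ammonium group is protected from fragmentation. Ipso-bromodecarboxylation of F7 with NBS in MeCN/H2O at rt comes back to the route at 15, replacing steps 4 to 6. This last reaction is the least certain of the three fallbacks.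

Further compounds
F1 | step 2 | methyl (2Z)-2-[(tert-butoxycarbonyl)amino]-3-(2,4,5-tribromophenyl)prop-2-enoate | COC(=O)/C(NC(=O)OC(C)(C)C)=C/c1cc(Br)c(Br)cc1Br
F2 | step 2 | 1-tert-butyl 2-methyl 5,6-dibromo-1H-indole-1,2-dicarboxylate | COC(=O)c1cc2cc(Br)c(Br)cc2n1C(=O)OC(C)(C)C
F3 | step 6 | 3,3,5,6-tetrabromo-1-methyl-1,3-dihydro-2H-indol-2-one | CN1C(=O)C(Br)(Br)c2cc(Br)c(Br)cc21
F4 | step 6 | 5,6-dibromo-1-methyl-1,3-dihydro-2H-indol-2-one | CN1C(=O)Cc2cc(Br)c(Br)cc21
F5 | step 6 | 2,5,6-tribromo-1-methyl-1H-indole-3-carbaldehyde | Cn1c(Br)c(C=O)c2cc(Br)c(Br)cc21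
F6 | step 4 | methyl 5,6-dibromo-3-[(dimethylamino)methyl]-1-methyl-1H-indole-2-carboxylate | COC(=O)c1c(CN(C)C)c2cc(Br)c(Br)cc2n1C
F7 | step 4 | 5,6-dibromo-3-[(dimethylamino)methyl]-1-methyl-1H-indole-2-carboxylic acid | CN(C)Cc1c(C(=O)O)n(C)c2cc(Br)c(Br)cc12
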